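# Proposed synthesis of CNP0149861.1 by closure of ring A onto a chiral-pool arylidene cyclohexanone

Drimane numbering is used for the terpene part (C1–C10, with C11 as the benzylic carbon) and primed numbers for the arene (C1′ bonded to C11).

## Analysis of the target

The target 18 is a drimane-type sesquiterpene joined through C11 to a pentasubstituted benzene. Rings A and B form a trans-decalin with a gem-dimethyl group at C4, a methyl group on the quaternary carbon C10, a methyl group at C8 and an exocyclic trisubstituted double bond C9=C11. The three stereocentres C5, C8 and C10 are all (S): H5 is anti to the C10 methyl group (trans fusion), and the C8 methyl group is syn to the C10 methyl group, so the two stand 1,3-diaxial across the sp2 carbon C9. The double bond is (E), with the aryl group on the C8 side. The arene carries a hydrogen sulfate at C2′, a formyl group at C3′ and a free catechol at C4′/C5′. The sulfate does not survive strong protic or Lewis acids, the catechol is oxidised by air in base, and the electron-rich styrene is protonated by strong acid, after which a free C2′ hydroxyl can cyclise onto the terpene. The hard parts are the quaternary C10 next to the fully substituted C9, the strained syn arrangement of the two methyl groups, the alkene geometry, and an order of events that places one sulfate on one of three phenolic oxygens. The strategy rests on three readings of the structure: C9=C11 with the aryl group cis to C8 is the (E)-arylidene of a C10 ketone; ring B with its C8 methyl group is a 3-methylcyclohexanone unit of (S) configuration; and C10, flanked by C9=C11 and the oxygenated arene, is the terminus of a strongly stabilised allyl cation that a nucleophilic C1 can capture to close ring A.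

## Retrosynthetic reasoning

**18 ⇐ 17.** The O–benzyl bonds at C4′ and C5′ are cut last. The catechol is the most oxidisable part of the molecule, and benzyl ethers can be removed by hydrogenolysis, without the strong acid that would cleave the aryl sulfate. Methyl ethers at these positions could not be removed once the sulfate is present. The forward step must leave the hindered C9=C11 alkene and the aldehyde alone.

**17 ⇐ 16 ⇐ 15.** The S–O bond at C2′ is cut and the C2′ oxygen traced back to a MOM ether. With O4′ and O5′ blocked, 16 has a single free phenol, so sulfation needs no selectivity. The MOM group can be removed by mild acid, helped by the ortho formyl group, while the benzyl ethers stay.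

**15 ⇐ 13 (through 14).** The C3′–CHO bond is cut. C3′ lies between the MOM ether and a benzyloxy group, the classical site for directed lithiation. The formyl carbon therefore comes in late, after the organometallic addition and the hydrazone chemistry that a free aldehyde would not survive.

**13 ⇐ 11 ⇐ 10.** A carbonyl group is put back at C2. It has no place in 18 but is what makes the closure of ring A possible. It lies between two methylene groups, so it forms the sulfonylhydrazone 11 readily and is removed by hydride reduction (through 12) under neutral conditions.

**10 ⇐ 9.** The C1–C10 bond is cut. This bond creates the quaternary centre and closes ring A. Cutting it leaves C10 as a carbinol carbon that is allylic to C9=C11 and conjugated to the oxygenated arene, and C1 as the methyl carbon of a C2 methyl ketone. Cutting C5–C10 or C4–C5 instead would not use the arylidene unit. The forward reaction must ionise the C10 hydroxyl of 9 and let C1 bond to C10 on the face that gives the trans fusion.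

**9 ⇐ 8 ⇐ 7.** The C2 carbonyl oxygen is removed to leave a terminal alkene, and the C10 methyl group is cut from a C10 ketone. A free methyl ketone in the side chain would survive neither the methyl addition at C10 nor the condensation at C9, where its own methyl group would react first. An allyl group is inert in both and is oxidised afterwards. The methyl group must add to the carbonyl of the hindered enone 7 without conjugate addition or enolisation.

**7 ⇐ 6 + 3.** The C9=C11 double bond is cut as an aldol condensation. 6 has a single α-methylene group, so regiochemistry is not in question, and the condensation gives the (E) geometry. The relative configuration C5/C8 is settled here by equilibration.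

**6 ⇐ 4 + 5.** The C3–C4 bond is cut as a conjugate allylation. 4 already contains ring B, the C10 carbonyl, C8 with its methyl group in the (S) configuration, and C4 with both methyl groups as an isopropylidene group on C5. One C–C bond completes the side chain, and the question of which α-position of a 3-methylcyclohexanone is functionalised does not arise.

**3 ⇐ 2 ⇐ 1.** The arene is traced back to the commercial trihydroxy aldehyde 1 by cutting the MOM and benzyl C–O bonds. The chelated 2-hydroxyl reacts last, which gives the differentiation between O2′ and O4′/O5′ that the end game needs.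

## Alternatives that were turned down

**Alternative 1:** Ring B is disconnected at C9–C10 by a retro-Ireland–Claisen step. This leads to the cis-δ-lactone A1, in which C11 is the lactone carbonyl, C6 carries the ring oxygen and a 2,6,6-trimethylcyclohexenyl group (the future ring A), and C8 already bears its methyl group.
- Forward key step: after enolisation and O-silylation, A1 would undergo the [3,3] shift on warming. Because C9 and C6 are tied together by C8–C7, the six-atom array can only be a boat. The C6–O bond breaks, C9–C10 forms, and the acid A2 with a C5=C6 double bond results.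
- For: C10 is set by suprafacial chirality transfer from the C6–O stereocentre through a rigid cyclic transition state. This is a more dependable source of configuration at the quaternary centre than the conformational bias relied on in step 7.
- Against: the new bond must form at the fully substituted end of a tetrasubstituted double bond in a boat geometry, where ionisation of the allylic C6–O bond and elimination compete. In A2, C9 is an sp3 stereocentre that must be destroyed again: the acid has to become an aryl ketone and then the C9=C11 alkene by reduction and dehydration next to the quaternary C10, with risk of a 1,2-methyl shift and of E/Z mixtures. C5=C6 must also be hydrogenated from the face away from the C10 methyl group, and A1 itself needs an enantioselective synthesis of two stereocentres.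
- Comparison: in the chosen route 7 already holds C9=C11 with the right geometry, and two further steps set up the cyclisation. Alternative 1 is longer after its key step and spends stereocontrol on a centre that is not kept.

**Alternative 2:** The C9=C11 double bond is disconnected as a two-stage carbonyl–olefin exchange between the trans-decalin A3, with an exocyclic methylene group at C9, and the aryl aldehyde A4 (catechol as pivalates, C2′ as MOM ether).
- Forward key step: irradiation would excite A4. Its carbonyl oxygen adds to the CH2 terminus and its carbon (C11) bonds to C9 through the tertiary 1,4-biradical, giving the spiro-oxetane A5. Cycloreversion in the other sense would then expel formaldehyde and leave C9=C11.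
- For: it is the most convergent plan. It joins the halves late at a position too hindered for ordinary olefination, needs no C10 carbonyl, and exposes the acid-sensitive styrene only at the end. On convergence it is stronger than the chosen route.
- Against: A3 contains all three stereocentres, including the quaternary C10 and the syn 8-methyl group, so the real stereochemical problem is only moved into the preparation of A3. Oxygenated benzaldehydes have low-lying π,π* states and add poorly, the allylic C8–H invites hydrogen abstraction, and the alkene is flanked by C10 and C8. The fragmentation passes through a C11 benzylic cation next to C9 and C10, where ring expansion or methyl shift can compete, and the alkene geometry is set only by thermodynamics.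
- Comparison: the chosen route forms C9=C11 by a condensation whose (E) outcome is secure and then uses the same unit to make C10.

**Alternative 3:** Both rings are disconnected at once, at C5–C10 and C8–C9, to the acyclic trienone A6. In A6 an aryl enone (C11 carbonyl, C9=C10 bearing the C10 methyl group) is linked through C1–C4 to an (E,E)-diene C5–C8.
- Forward key step: a chiral Lewis acid bound to the ketone would promote an intramolecular Diels–Alder reaction through the carbonyl-endo transition state with the tether exo. This gives the trans-fused adduct A7, with the C8 methyl group, the C9 aroyl group and the C10 methyl group all cis, and a C6=C7 double bond.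
- For: one step forms two rings, two C–C bonds and four stereocentres from an achiral chain. The required diastereomer is the one that endo selectivity and the alkene geometries predict, and the absolute configuration would come from a catalyst. In bond economy and in the source of chirality it is stronger than the chosen route.
- Against: the dienophile is a β,β-disubstituted enone whose activating carbonyl is conjugated to a very electron-rich arene and which must form a quaternary centre, so reactivity is low. Enantiocontrol by one-point binding of such a ketone cannot be counted on. Afterwards C6=C7 must be hydrogenated and the C11 ketone turned into the C9=C11 alkene by reduction and dehydration, with the rearrangement and E/Z risks of Alternative 1, and the C9 stereocentre is lost again.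
- Comparison: the chosen route accepts a chiral-pool start and a longer path to ring A. In return C9=C11 is in place from step 4, and only one step, the cation capture, has an uncertain stereochemical outcome.

Key step: step 7

## Route

Remark: the sulfate monoesters 17 and 18 are written as free acids, as in the target structure; they would be handled as sodium salts, and 18 set free at the end on an acid-form cation-exchange resin.

Remark: (S)-(−)-pulegone (4), the less common enantiomer of the natural ketone, is taken to be purchasable.

Step 1
Reactants: 1 2,4,5-trihydroxybenzaldehyde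
Product: 2 4,5-bis(benzyloxy)-2-hydroxybenzaldehyde
Conditions: BnBr (2.05 equiv), K2CO3 (2.1 equiv), DMF, 0 °C → rt, Ar
Reagents that add atoms: benzyl bromide, BrCc1ccccc1
Why: Williamson etherification under weak-base control; the 2-hydroxyl is held in a hydrogen bond to the formyl group and is the least nucleophilic of the three, so two equivalents of benzyl bromide should be taken up at O4 and O5, as is usual for polyhydroxylated 2-hydroxybenzaldehydes.

Step 2
Reactants: 2 4,5-bis(benzyloxy)-2-hydroxybenzaldehyde
Product: 3 4,5-bis(benzyloxy)-2-(methoxymethoxy)benzaldehyde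
Conditions: MOMCl, i-Pr2NEt, CH2Cl2, 0 °C → reflux
Reagents that add atoms: chloromethyl methyl ether, COCCl
Why: O-alkylation of the remaining chelated phenol to the MOM acetal; this group withstands the bases and organometallic reagents that follow, later directs lithiation to C3′, and can be removed without touching the benzyl ethers.

Step 3
Reactants: 4 (S)-(−)-pulegone [(5S)-5-methyl-2-(propan-2-ylidene)cyclohexan-1-one]; 5 allyltrimethylsilane
Product: 6 (5S)-5-methyl-2-(2-methylpent-4-en-2-yl)cyclohexan-1-one (mixture of C2 epimers)
Conditions: TiCl4 (1.1 equiv), CH2Cl2, −78 °C; then H2O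
Reagents that add atoms: none
Why: Hosomi–Sakurai conjugate allylation of a β,β-disubstituted enone; TiCl4 activates the carbonyl and the allylsilane attacks the isopropylidene carbon, which creates the quaternary C4 with its two methyl groups and brings in C3–C1 as a latent acetonyl group. The C8 stereocentre is not enolisable and is untouched; the new α-centre (C5) forms as an epimer mixture that is corrected in step 4.

Step 4
Reactants: 6 (5S)-5-methyl-2-(2-methylpent-4-en-2-yl)cyclohexan-1-one; 3 4,5-bis(benzyloxy)-2-(methoxymethoxy)benzaldehyde
Product: 7 (2E,3S,6S)-2-{[4,5-bis(benzyloxy)-2-(methoxymethoxy)phenyl]methylidene}-3-methyl-6-(2-methylpent-4-en-2-yl)cyclohexan-1-one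
Conditions: KOH, EtOH, reflux
Reagents that add atoms: none
Why: Claisen–Schmidt aldol condensation at the only α-methylene group (C9) with a non-enolisable aldehyde; dehydration gives the conjugated (E)-arylidene with the aryl group turned away from the carbonyl and therefore towards C8, and allylic 1,3-strain then forces the C8 methyl group axial, as is known for arylidene derivatives of menthone. Under the basic conditions C5 epimerises through the enolate to the isomer with the bulky side chain equatorial, which is the cis (3S,6S) isomer needed; the C8 hydrogen lies in the plane of the enone and should not be removed.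

Step 5
Reactants: 7 (2E,3S,6S)-2-{[4,5-bis(benzyloxy)-2-(methoxymethoxy)phenyl]methylidene}-3-methyl-6-(2-methylpent-4-en-2-yl)cyclohexan-1-one
Product: 8 (1R,2E,3S,6S)-2-{[4,5-bis(benzyloxy)-2-(methoxymethoxy)phenyl]methylidene}-1,3-dimethyl-6-(2-methylpent-4-en-2-yl)cyclohexan-1-ol
Conditions: MeLi, CeCl3 (anhydrous), THF, −78 °C; NH4Cl (aq.)
Reagents that add atoms: methyllithium, [Li]C
Why: 1,2-addition of the organocerium reagent formed from MeLi and CeCl3, which is weakly basic and adds to hindered, enolisable, conjugated ketones at the carbonyl carbon. Attack anti to the axial C8 methyl group should give mainly the epimer drawn, but the configuration at C10 is of no consequence because this centre is ionised in step 7.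

Step 6
Reactants: 8 (1R,2E,3S,6S)-2-{[4,5-bis(benzyloxy)-2-(methoxymethoxy)phenyl]methylidene}-1,3-dimethyl-6-(2-methylpent-4-en-2-yl)cyclohexan-1-ol
Product: 9 4-[(1S,2R,3E,4S)-3-{[4,5-bis(benzyloxy)-2-(methoxymethoxy)phenyl]methylidene}-2-hydroxy-2,4-dimethylcyclohexyl]-4-methylpentan-2-one
Conditions: PdCl2 (10 mol %), CuCl (1 equiv), O2 (1 atm), DMF/H2O (7:1), rt
Reagents that add atoms: water, O
Why: Tsuji–Wacker oxidation; divalent palladium activates only the monosubstituted terminal alkene, water adds at the internal carbon and the methyl ketone results, while the hindered trisubstituted styrene is inert. CuCl and O2 reoxidise the palladium, and the medium is only weakly acidic, so the tertiary alcohol should survive.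

Step 7
Reactants: 9 4-[(1S,2R,3E,4S)-3-{[4,5-bis(benzyloxy)-2-(methoxymethoxy)phenyl]methylidene}-2-hydroxy-2,4-dimethylcyclohexyl]-4-methylpentan-2-one
Product: 10 (4aS,7S,8E,8aS)-8-{[4,5-bis(benzyloxy)-2-(methoxymethoxy)phenyl]methylidene}-4,4,7,8a-tetramethyloctahydronaphthalen-2(1H)-one
Conditions: CF3SO3H (10 mol %), (CF3)2CHOH/CH2Cl2 (1:4), 0.01 M, −40 → 0 °C; then Et3N
Reagents that add atoms: none
Why: The acid turns the tertiary C10 hydroxyl into a leaving group and gives an allyl cation spread over C10, C9, C11 and the ortho- and para-oxygenated arene, and the same acid equilibrates the methyl ketone with its enols. The closest known reaction type is the acid-mediated dehydrative SN1 alkylation of enolisable carbonyl compounds by allylic and benzylic alcohols, here in its intramolecular cation–enol form. Ring A closes in a 6-(enolendo)-exo-trig mode: the C1 enol carbon, three atoms from C5, bonds to C10 and C9=C11 is restored outside the new ring, whereas attack at C11 would need an eight-membered ring and the C3 enol could only give a cyclobutane. Capture of the cation by the carbonyl oxygen and loss of a proton are reversible under the conditions and feed back into the cation, while C–C bond formation is not. The new stereocentre C10 is set by the conformation of ring B: allylic 1,3-strain with the aryl group on C11 keeps the C8 methyl group pseudoaxial, the C5 tether is pseudoequatorial and cis to it, and C1 reaches C10 through a chair-like fold on the face away from the C8 methyl group, which gives the trans fusion and leaves the C10 methyl group axial and syn to the C8 methyl group. The alkene geometry is kept because a cation with the aryl group turned towards C10 would clash with the C10 methyl group and C5. The step needs ionisation of C10–OH without cleavage of the MOM or benzyl ethers; the stability of the cation allows catalytic acid at low temperature in an ionising, weakly nucleophilic medium, and the C2′ oxygen must stay protected because a free phenol would trap the cation as a chromene.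

Step 8
Reactants: 10 (4aS,7S,8E,8aS)-8-{[4,5-bis(benzyloxy)-2-(methoxymethoxy)phenyl]methylidene}-4,4,7,8a-tetramethyloctahydronaphthalen-2(1H)-one
Product: 11 N′-[(4aS,7S,8E,8aS)-8-{[4,5-bis(benzyloxy)-2-(methoxymethoxy)phenyl]methylidene}-4,4,7,8a-tetramethyloctahydronaphthalen-2(1H)-ylidene]-4-methylbenzenesulfonohydrazide
Conditions: TsNHNH2, EtOH, 70 °C
Reagents that add atoms: 4-methylbenzenesulfonohydrazide, Cc1ccc(cc1)S(=O)(=O)NN
Why: Condensation of the C2 ketone, which is flanked by two methylene groups, with tosylhydrazide; no acid is added so that the MOM ether and the styrene are not put at risk.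

Step 9
Reactants: 11 N′-[(4aS,7S,8E,8aS)-8-{[4,5-bis(benzyloxy)-2-(methoxymethoxy)phenyl]methylidene}-4,4,7,8a-tetramethyloctahydronaphthalen-2(1H)-ylidene]-4-methylbenzenesulfonohydrazide
Product: 13 1,2-bis(benzyloxy)-4-(methoxymethoxy)-5-{(E)-[(2S,4aS,8aS)-2,5,5,8a-tetramethyloctahydronaphthalen-1(2H)-ylidene]methyl}benzene, via N-boryl tosylhydrazide 12 (not isolated)
Conditions: catecholborane, CHCl3, 0 °C → rt; then NaOAc·3H2O, reflux
Reagents that add atoms: none
Why: Caglioti-type reduction of a tosylhydrazone under neutral conditions; catecholborane delivers hydride to the C=N carbon, and acetate then triggers loss of sulfinate and dinitrogen with delivery of hydrogen to C2. This avoids the strong base and heat of a Wolff–Kishner reduction, which could move the C9=C11 double bond into the ring and erase C8.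

Step 10
Reactants: 13 1,2-bis(benzyloxy)-4-(methoxymethoxy)-5-{(E)-[(2S,4aS,8aS)-2,5,5,8a-tetramethyloctahydronaphthalen-1(2H)-ylidene]methyl}benzene
Product: 15 2,3-bis(benzyloxy)-6-(methoxymethoxy)-5-{(E)-[(2S,4aS,8aS)-2,5,5,8a-tetramethyloctahydronaphthalen-1(2H)-ylidene]methyl}benzaldehyde, via C3′ aryllithium 14 (not isolated)
Conditions: n-BuLi, TMEDA, THF, −78 → 0 °C; DMF, −78 °C → rt; NH4Cl (aq.)
Reagents that add atoms: N,N-dimethylformamide, CN(C)C=O
Why: Directed ortho-metalation and formylation; C3′–H lies between the MOM ether and a benzyloxy group and is the most acidic and best coordinated aryl position, so lithiation should occur there and DMF then delivers the formyl group. C6′–H has only one ortho oxygen.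

Step 11
Reactants: 15 2,3-bis(benzyloxy)-6-(methoxymethoxy)-5-{(E)-[(2S,4aS,8aS)-2,5,5,8a-tetramethyloctahydronaphthalen-1(2H)-ylidene]methyl}benzaldehyde
Product: 16 2,3-bis(benzyloxy)-6-hydroxy-5-{(E)-[(2S,4aS,8aS)-2,5,5,8a-tetramethyloctahydronaphthalen-1(2H)-ylidene]methyl}benzaldehyde
Conditions: 2 M HCl (aq.), THF, 40 °C
Reagents that add atoms: none
Why: Acid hydrolysis of the MOM acetal, assisted by the ortho formyl group, under conditions too mild to cleave benzyl ethers or to protonate the styrene, which is now less electron-rich; the freed phenol is hydrogen-bonded to the aldehyde.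

Step 12
Reactants: 16 2,3-bis(benzyloxy)-6-hydroxy-5-{(E)-[(2S,4aS,8aS)-2,5,5,8a-tetramethyloctahydronaphthalen-1(2H)-ylidene]methyl}benzaldehyde
Product: 17 3,4-bis(benzyloxy)-2-formyl-6-{(E)-[(2S,4aS,8aS)-2,5,5,8a-tetramethyloctahydronaphthalen-1(2H)-ylidene]methyl}phenyl hydrogen sulfate (isolated as its sodium salt)
Conditions: SO3·pyridine (5 equiv), pyridine, 50 °C; then NaHCO3 (aq.)
Reagents that add atoms: sulfur trioxide–pyridine complex, O=S(=O)=O.c1ccncc1
Why: O-sulfation of the single free phenol; the two catechol oxygens are still benzylated, so the sulfate can only go to C2′.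

Step 13
Reactants: 17 3,4-bis(benzyloxy)-2-formyl-6-{(E)-[(2S,4aS,8aS)-2,5,5,8a-tetramethyloctahydronaphthalen-1(2H)-ylidene]methyl}phenyl hydrogen sulfate
Product: 18 2-formyl-3,4-dihydroxy-6-{(E)-[(2S,4aS,8aS)-2,5,5,8a-tetramethyloctahydronaphthalen-1(2H)-ylidene]methyl}phenyl hydrogen sulfate (CNP0149861.1)
Conditions: H2 (1 atm), Pd/C (10 wt %), EtOAc/MeOH, rt, stopped after 2 equiv H2; cation-exchange resin (acid form)
Reagents that add atoms: none
Why: Hydrogenolysis of the two benzyl aryl ethers on palladium under neutral conditions, which aryl sulfate salts tolerate. The C9=C11 alkene is trisubstituted, flanked by a quaternary carbon and shielded on one face by two axial methyl groups, so O-debenzylation should be much faster than its reduction or that of the chelated aldehyde.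

## Compound list

1 | 2,4,5-trihydroxybenzaldehyde | O=Cc1cc(O)c(O)cc1O | starting material
2 | 4,5-bis(benzyloxy)-2-hydroxybenzaldehyde | O=Cc1cc(OCc2ccccc2)c(OCc2ccccc2)cc1O | intermediate
3 | 4,5-bis(benzyloxy)-2-(methoxymethoxy)benzaldehyde | COCOc1cc(OCc2ccccc2)c(OCc2ccccc2)cc1C=O | intermediate
4 | (S)-(−)-pulegone, (5S)-5-methyl-2-(propan-2-ylidene)cyclohexan-1-one | C[C@H]1CCC(=C(C)C)C(=O)C1 | starting material
5 | allyltrimethylsilane | C=CC[Si](C)(C)C | starting material
6 | (5S)-5-methyl-2-(2-methylpent-4-en-2-yl)cyclohexan-1-one, mixture of C2 epimers | C[C@H]1CCC(C(C)(C)CC=C)C(=O)C1 | intermediate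
7 | (2E,3S,6S)-2-{[4,5-bis(benzyloxy)-2-(methoxymethoxy)phenyl]methylidene}-3-methyl-6-(2-methylpent-4-en-2-yl)cyclohexan-1-one | C[C@H]1CC[C@@H](C(C)(C)CC=C)C(=O)/C1=C/c1cc(OCc2ccccc2)c(OCc2ccccc2)cc1OCOC | intermediate
8 | (1R,2E,3S,6S)-2-{[4,5-bis(benzyloxy)-2-(methoxymethoxy)phenyl]methylidene}-1,3-dimethyl-6-(2-methylpent-4-en-2-yl)cyclohexan-1-ol (expected major C1 epimer) | C[C@H]1CC[C@@H](C(C)(C)CC=C)[C@@](C)(O)/C1=C/c1cc(OCc2ccccc2)c(OCc2ccccc2)cc1OCOC | intermediate
9 | 4-[(1S,2R,3E,4S)-3-{[4,5-bis(benzyloxy)-2-(methoxymethoxy)phenyl]methylidene}-2-hydroxy-2,4-dimethylcyclohexyl]-4-methylpentan-2-one | C[C@H]1CC[C@@H](C(C)(C)CC(C)=O)[C@@](C)(O)/C1=C/c1cc(OCc2ccccc2)c(OCc2ccccc2)cc1OCOC | intermediate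
10 | (4aS,7S,8E,8aS)-8-{[4,5-bis(benzyloxy)-2-(methoxymethoxy)phenyl]methylidene}-4,4,7,8a-tetramethyloctahydronaphthalen-2(1H)-one | C[C@H]1CC[C@H]2C(C)(C)CC(=O)C[C@]2(C)/C1=C/c1cc(OCc3ccccc3)c(OCc3ccccc3)cc1OCOC | intermediate
11 | tosylhydrazone of 10 at C2 (C=N geometry not defined) | C[C@H]1CC[C@H]2C(C)(C)CC(=NNS(=O)(=O)c3ccc(C)cc3)C[C@]2(C)/C1=C/c1cc(OCc3ccccc3)c(OCc3ccccc3)cc1OCOC | intermediate
12 | N-(1,3,2-benzodioxaborol-2-yl) tosylhydrazide from hydride addition to 11 (C2 configuration not defined) | C[C@H]1CC[C@H]2C(C)(C)CC(N(NS(=O)(=O)c3ccc(C)cc3)B3Oc4ccccc4O3)C[C@]2(C)/C1=C/c1cc(OCc3ccccc3)c(OCc3ccccc3)cc1OCOC | intermediate (not isolated)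
13 | 1,2-bis(benzyloxy)-4-(methoxymethoxy)-5-{(E)-[(2S,4aS,8aS)-2,5,5,8a-tetramethyloctahydronaphthalen-1(2H)-ylidene]methyl}benzene | C[C@H]1CC[C@H]2C(C)(C)CCC[C@]2(C)/C1=C/c1cc(OCc3ccccc3)c(OCc3ccccc3)cc1OCOC | intermediate
14 | C3′ aryllithium of 13 | C[C@H]1CC[C@H]2C(C)(C)CCC[C@]2(C)/C1=C/c1cc(OCc3ccccc3)c(OCc3ccccc3)c([Li])c1OCOC | intermediate (not isolated)
15 | 2,3-bis(benzyloxy)-6-(methoxymethoxy)-5-{(E)-[(2S,4aS,8aS)-2,5,5,8a-tetramethyloctahydronaphthalen-1(2H)-ylidene]methyl}benzaldehyde | C[C@H]1CC[C@H]2C(C)(C)CCC[C@]2(C)/C1=C/c1cc(OCc3ccccc3)c(OCc3ccccc3)c(C=O)c1OCOC | intermediate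
16 | 2,3-bis(benzyloxy)-6-hydroxy-5-{(E)-[(2S,4aS,8aS)-2,5,5,8a-tetramethyloctahydronaphthalen-1(2H)-ylidene]methyl}benzaldehyde | C[C@H]1CC[C@H]2C(C)(C)CCC[C@]2(C)/C1=C/c1cc(OCc3ccccc3)c(OCc3ccccc3)c(C=O)c1O | intermediate
17 | 3,4-bis(benzyloxy)-2-formyl-6-{(E)-[(2S,4aS,8aS)-2,5,5,8a-tetramethyloctahydronaphthalen-1(2H)-ylidene]methyl}phenyl hydrogen sulfate | C[C@H]1CC[C@H]2C(C)(C)CCC[C@]2(C)/C1=C/c1cc(OCc3ccccc3)c(OCc3ccccc3)c(C=O)c1OS(=O)(=O)O | intermediate
18 | 2-formyl-3,4-dihydroxy-6-{(E)-[(2S,4aS,8aS)-2,5,5,8a-tetramethyloctahydronaphthalen-1(2H)-ylidene]methyl}phenyl hydrogen sulfate | C[C@H]1CC[C@H]2C(C)(C)CCC[C@]2(C)/C1=C/c1cc(O)c(O)c(C=O)c1OS(=O)(=O)O | target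

## Step count and least certain steps

Total step count: 13. Longest linear sequence: 12 steps (1 → 2 → 3, then steps 4 to 13); the terpene branch from 4 is 11 steps.

**Step 7 (key step).** The most likely failure is poor facial selectivity in the capture at C10. Both faces develop a 1,3-diaxial contact with the C8 methyl group, so the preference for the trans fusion rests on the chair-like fold of the tether alone. In addition the enol is present only in low concentration, so proton loss and oligomerisation of the cation can win, and the acid can cleave the MOM ether. Fallback: from 9, kinetic enolisation of the methyl ketone towards C1 with LiN(i-Pr)2 and trapping with Me3SiCl, which also silylates the alkoxide, gives the bis-silylated enol ether F1. Ionisation with catalytic Me3SiOSO2CF3 in CH2Cl2 at −78 °C then closes ring A as an intramolecular Mukaiyama-type SN1 alkylation with a regiodefined nucleophile and without protic acid. This returns to the route at 10.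

**Step 6.** The tertiary allylic alcohol may ionise and dehydrate under the acid generated in the copper chloride medium, or the tertiary hydroxyl may add to the palladium-bound alkene in place of water. Fallback: from 7, the Wacker oxidation is run at the enone stage to give the enedione F2. Its saturated methyl ketone is ketalised selectively with ethylene glycol and pyridinium tosylate, the hindered conjugated C10 carbonyl being left, to give the dioxolane F3. MeLi/CeCl3 then gives the ketal alcohol F4. Under the acid of step 7 the water released on ionisation hydrolyses the ketal, 9 forms in the flask and cyclises, so this path rejoins the route at 10.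

**Step 4.** Condensation may be slow or incomplete because the ketone is hindered and the aldehyde is deactivated by three oxygen donors; long exposure to base could then erode C8 through the extended enolate. Fallback: from 6, kinetic deprotonation at C9 with LiN(i-Pr)2 at −78 °C and addition of 3 gives the aldol adduct F5. Mesylation gives the mesylate F6 (not isolated), and DBU eliminates and equilibrates C5 and the alkene geometry, returning to 7.

**Step 10.** Deprotonation of the benzylic CH2 groups of the benzyl ethers, followed by 1,2-Wittig rearrangement, may compete with ring lithiation. Fallback: from 13, the MOM group is removed with ZnBr2 and n-PrSH to give the phenol F7. Magnesium phenoxide-directed ortho-formylation (MgCl2, Et3N, paraformaldehyde, MeCN, reflux) then places the formyl group at the only free ortho position, C3′, and returns directly to 16.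

**Step 13.** Over-reduction is the risk: hydrogenation of the C9=C11 double bond, or hydrogenolysis of the formyl group once its neighbouring hydroxyl is free. Fallback: from 16, sulfation with 2,2,2-trichloroethyl chlorosulfate (DMAP, Et3N) gives the trichloroethyl sulfate diester F8, which tolerates Lewis acid. BCl3 with pentamethylbenzene at −78 °C removes both benzyl groups to give the catechol F9, and Zn with HCO2NH4 in MeOH removes the trichloroethyl group to give 18.

## Further compounds

F1 | step 7 | bis(trimethylsilyl) derivative of 9: C10 trimethylsilyl ether and C1=C2 trimethylsilyl enol ether | C[C@H]1CC[C@@H](C(C)(C)CC(=C)O[Si](C)(C)C)[C@@](C)(O[Si](C)(C)C)/C1=C/c1cc(OCc2ccccc2)c(OCc2ccccc2)cc1OCOC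
F2 | step 6 | enedione: 4-methylpentan-2-one side chain on the (2E,3S,6S)-arylidene cyclohexanone (Wacker product of 7) | C[C@H]1CC[C@@H](C(C)(C)CC(C)=O)C(=O)/C1=C/c1cc(OCc2ccccc2)c(OCc2ccccc2)cc1OCOC
F3 | step 6 | 1,3-dioxolane ketal of F2 at the side-chain ketone | C[C@H]1CC[C@@H](C(C)(C)CC2(C)OCCO2)C(=O)/C1=C/c1cc(OCc2ccccc2)c(OCc2ccccc2)cc1OCOC
F4 | step 6 | C10 tertiary alcohol from methyl addition to F3 | C[C@H]1CC[C@@H](C(C)(C)CC2(C)OCCO2)[C@@](C)(O)/C1=C/c1cc(OCc2ccccc2)c(OCc2ccccc2)cc1OCOC
F5 | step 4 | aldol adduct of 6 and 3 (β-hydroxy ketone, mixture at C5, C9 and C11) | C[C@H]1CCC(C(C)(C)CC=C)C(=O)C1C(O)c1cc(OCc2ccccc2)c(OCc2ccccc2)cc1OCOC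
F6 | step 4 | methanesulfonate of F5 | C[C@H]1CCC(C(C)(C)CC=C)C(=O)C1C(OS(C)(=O)=O)c1cc(OCc2ccccc2)c(OCc2ccccc2)cc1OCOC
F7 | step 10 | 4,5-bis(benzyloxy)-2-{(E)-[(2S,4aS,8aS)-2,5,5,8a-tetramethyloctahydronaphthalen-1(2H)-ylidene]methyl}phenol | C[C@H]1CC[C@H]2C(C)(C)CCC[C@]2(C)/C1=C/c1cc(OCc3ccccc3)c(OCc3ccccc3)cc1O
F8 | step 13 | aryl 2,2,2-trichloroethyl sulfate of 16 | C[C@H]1CC[C@H]2C(C)(C)CCC[C@]2(C)/C1=C/c1cc(OCc3ccccc3)c(OCc3ccccc3)c(C=O)c1OS(=O)(=O)OCC(Cl)(Cl)Cl
F9 | step 13 | debenzylated F8 (free catechol, trichloroethyl sulfate) | C[C@H]1CC[C@H]2C(C)(C)CCC[C@]2(C)/C1=C/c1cc(O)c(O)c(C=O)c1OS(=O)(=O)OCC(Cl)(Cl)Cl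
A1 | alternative 1 | (4S,6S)-4-methyl-6-(2,6,6-trimethylcyclohex-1-en-1-yl)oxan-2-one (cis-δ-lactone) | C[C@@H]1CC(=O)O[C@@H](C1)C1=C(C)CCCC1(C)C
A2 | alternative 1 | (1R,2S,8aR)-2,5,5,8a-tetramethyl-1,2,3,5,6,7,8,8a-octahydronaphthalene-1-carboxylic acid | C[C@H]1CC=C2C(C)(C)CCC[C@]2(C)[C@@H]1C(=O)O
A3 | alternative 2 | (2S,4aS,8aS)-2,5,5,8a-tetramethyl-1-methylidenedecahydronaphthalene | C[C@H]1CC[C@H]2C(C)(C)CCC[C@]2(C)C1=C
A4 | alternative 2 | 4-formyl-5-(methoxymethoxy)-1,2-phenylene bis(2,2-dimethylpropanoate) | O=Cc1cc(OC(=O)C(C)(C)C)c(OC(=O)C(C)(C)C)cc1OCOC
A5 | alternative 2 | spiro-oxetane with C9 as spiro centre, O–CH2 and the aryl group on C11 | C[C@H]1CC[C@H]2C(C)(C)CCC[C@]2(C)[C@@]13CO[C@H]3c3cc(OC(=O)C(C)(C)C)c(OC(=O)C(C)(C)C)cc3OCOC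
A6 | alternative 3 | (2E,8E,10E)-1-[4,5-dimethoxy-2-(methoxymethoxy)phenyl]-3,7,7-trimethyldodeca-2,8,10-trien-1-one | C/C=C/C=C/C(C)(C)CCC/C(C)=C/C(=O)c1cc(OC)c(OC)cc1OCOC
A7 | alternative 3 | trans-fused cycloadduct with C6=C7, 8-methyl, 9-aroyl and 10-methyl all cis | C[C@H]1C=C[C@H]2C(C)(C)CCC[C@]2(C)[C@H]1C(=O)c1cc(OC)c(OC)cc1OCOC
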